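**Retrosynthetic overview**

1. Target ⇐ removal of two MOM ethers ⇐ pyran ring (O2–C3 bond) by silver-catalysed 6-endo-dig closure of the C1 hydroxyl onto an enyne acid, itself from Sonogashira coupling of a ring ethynyl group with (E)-3-iodoacrylic acid.
2. Aryl ester ⇐ acylation of the secondary hydroxyl of a cis-diol with the chloride of 2-methoxy-3,4-bis(methoxymethoxy)-6-methylbenzoic acid (six steps from p-cresol).
3. Cyclohexenone cis-diol ⇐ key step: α-ketol ring expansion of a 1-acetylcyclopent-2-en-1-ol (1,2-shift of the silyloxy-bearing ring carbon); it makes the six-membered ring and the tertiary carbinol.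
4. Ketol ⇐ 1-ethoxyvinyllithium addition to a 5-silyloxy-3-alkynyl-2-(silyloxymethyl)cyclopentenone ⇐ (R)-4-silyloxycyclopent-2-enone by Baylis–Hillman hydroxymethylation, acetylide addition and oxidative transposition.
5. Ring order: cyclopentene (bought) → cyclohexenone (ring expansion) → pyran (cyclisation); the arene is carried through from p-cresol.

Assumption: (R)-4-(silyloxy)cyclopent-2-enone and (E)-3-iodoacrylic acid are bought; one- and two-carbon units (formaldehyde, CO2, MeI, trimethylsilylacetylene, ethyl vinyl ether) are treated as reagents.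

Abbreviations: TBS = tert-butyldimethylsilyl; TBDPS = tert-butyldiphenylsilyl; TMS = trimethylsilyl; MOM = methoxymethyl; IBX = 2-iodoxybenzoic acid.

**Route**

Step 1
Reactants: 1 4-methylphenol (p-cresol)
Product: 3 4-methylbenzene-1,2-diol, via 4-methyl-1,2-benzoquinone 2 (not isolated)
Conditions: IBX, DMF, rt; then aq. Na2S2O4
Reagents that add atoms: 2-iodoxybenzoic acid (IBX), O=C1OI(O)(=O)c2ccccc12
Why: IBX ortho-oxygenation of a phenol gives the o-quinone (both ortho positions are equivalent) and dithionite reduces it to the catechol.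

Step 2
Reactants: 3 4-methylbenzene-1,2-diol
Product: 4 1,2-bis(methoxymethoxy)-4-methylbenzene
Conditions: NaH, MOMCl, DMF, 0 °C → rt
Reagents that add atoms: chloromethyl methyl ether, COCCl
Why: Williamson-type O-alkylation protects both phenols as MOM ethers, which later serve as ortho-directing groups and fall off with acid at the end.

Step 3
Reactants: 4 1,2-bis(methoxymethoxy)-4-methylbenzene
Product: 5 1-bromo-4,5-bis(methoxymethoxy)-2-methylbenzene
Conditions: NBS, MeCN, 0 °C → rt, dark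
Reagents that add atoms: N-bromosuccinimide, O=C1CCC(=O)N1Br
Why: Electrophilic aromatic bromination goes to the position para to one ether oxygen and ortho to methyl, as in 4-methylveratrole, and fixes where the carboxyl will sit.

Step 4
Reactants: 5 1-bromo-4,5-bis(methoxymethoxy)-2-methylbenzene
Product: 8 2-bromo-5,6-bis(methoxymethoxy)-3-methylphenol, via aryllithium 6 (not isolated), via diisopropyl arylboronate 7 (not isolated)
Conditions: LiN(i-Pr)2, B(OiPr)3, THF, −78 °C (in situ trap); then AcOH, 30% H2O2, 0 °C → rt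
Reagents that add atoms: hydrogen peroxide, OO
Why: Directed ortho-metalation removes the only C–H flanked by Br and OMOM, the in situ borate trap prevents halogen migration, and boronate oxidation gives the phenol.

Step 5
Reactants: 8 2-bromo-5,6-bis(methoxymethoxy)-3-methylphenol
Product: 9 1-bromo-2-methoxy-3,4-bis(methoxymethoxy)-6-methylbenzene
Conditions: MeI, K2CO3, DMF, rt
Reagents that add atoms: iodomethane, CI
Why: Williamson O-methylation of the single free phenol installs the methoxy group next to the future carboxyl.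

Step 6
Reactants: 9 1-bromo-2-methoxy-3,4-bis(methoxymethoxy)-6-methylbenzene
Product: 11 2-methoxy-3,4-bis(methoxymethoxy)-6-methylbenzoic acid, via aryllithium 10 (not isolated)
Conditions: n-BuLi, THF, −78 °C; CO2, −78 → 0 °C; then cold 1 M HCl to pH 3
Reagents that add atoms: carbon dioxide, O=C=O
Why: Bromine–lithium exchange followed by carboxylation puts the acid exactly where bromine was, so no regiochemical question arises.

Step 7
Reactants: 12 (4R)-4-[(TBS)oxy]cyclopent-2-en-1-one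
Product: 13 (4R)-4-[(TBS)oxy]-2-(hydroxymethyl)cyclopent-2-en-1-one
Conditions: 37% aq. HCHO, PBu3 (10 mol %), CHCl3/MeOH, rt
Reagents that add atoms: formaldehyde, C=O
Why: Morita–Baylis–Hillman α-hydroxymethylation of the enone brings in C1 of the pyran without touching the silyloxy stereocentre.

Step 8
Reactants: 13 (4R)-4-[(TBS)oxy]-2-(hydroxymethyl)cyclopent-2-en-1-one
Product: 14 (4R)-4-[(TBS)oxy]-2-{[(TBDPS)oxy]methyl}cyclopent-2-en-1-one
Conditions: TBDPSCl, imidazole, DMF, 0 °C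
Reagents that add atoms: tert-butyl(chloro)diphenylsilane, CC(C)(C)[Si](Cl)(c1ccccc1)c1ccccc1
Why: Silylation gives a primary silyl ether that is more robust than the secondary TBS ether and can be kept when the latter is removed.

Step 9
Reactants: 14 (4R)-4-[(TBS)oxy]-2-{[(TBDPS)oxy]methyl}cyclopent-2-en-1-one
Product: 15 (1S,4R)-4-[(TBS)oxy]-2-{[(TBDPS)oxy]methyl}-1-[(TMS)ethynyl]cyclopent-2-en-1-ol (major epimer)
Conditions: Me3SiC≡CH, n-BuLi, THF, −78 °C; then 14, −78 °C; aq. NH4Cl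
Reagents that add atoms: (trimethylsilyl)acetylene, C#C[Si](C)(C)C
Why: Lithium acetylide adds 1,2 to the enone carbonyl, mainly trans to the silyloxy group, and the new carbinol centre is erased in the next step so its ratio does not matter.

Step 10
Reactants: 15 (1S,4R)-4-[(TBS)oxy]-2-{[(TBDPS)oxy]methyl}-1-[(TMS)ethynyl]cyclopent-2-en-1-ol
Product: 16 (5R)-5-[(TBS)oxy]-2-{[(TBDPS)oxy]methyl}-3-[(TMS)ethynyl]cyclopent-2-en-1-one
Conditions: pyridinium chlorochromate (C5H5NH[CrO3Cl]), 4 Å MS, CH2Cl2, rt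
Reagents that add atoms: none
Why: Babler–Dauben oxidative 1,3-transposition of the tertiary allylic alcohol moves the oxygen next to the silyloxy carbon and leaves the alkyne on the β-carbon.

Step 11
Reactants: 16 (5R)-5-[(TBS)oxy]-2-{[(TBDPS)oxy]methyl}-3-[(TMS)ethynyl]cyclopent-2-en-1-one
Product: 18 1-[(1S,5R)-5-[(TBS)oxy]-2-{[(TBDPS)oxy]methyl}-1-hydroxy-3-[(TMS)ethynyl]cyclopent-2-en-1-yl]ethan-1-one, via enol ether carbinol 17 (not isolated)
Conditions: CH2=CHOEt, t-BuLi, THF, −78 → 0 °C; then 16, −78 °C; then 0.5 M aq. HCl, THF, 0 °C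
Reagents that add atoms: ethyl vinyl ether, C=COCC; water, O
Why: 1,2-Addition of the acyl anion equivalent 1-ethoxyvinyllithium occurs anti to the adjacent silyloxy group, so the new tertiary hydroxyl is cis to it (1S), and enol ether hydrolysis then gives the α-ketol.

Step 12
Reactants: 18 1-[(1S,5R)-5-[(TBS)oxy]-2-{[(TBDPS)oxy]methyl}-1-hydroxy-3-[(TMS)ethynyl]cyclopent-2-en-1-yl]ethan-1-one
Product: 19 (5R,6R)-5-[(TBS)oxy]-2-{[(TBDPS)oxy]methyl}-6-hydroxy-6-methyl-3-[(TMS)ethynyl]cyclohex-2-en-1-one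
Conditions: Sc(OTf)3 (15 mol %), 4 Å MS, CH2Cl2, −20 °C → rt
Reagents that add atoms: none
Why: Proposed new method: Sc(OTf)3 binds the tertiary hydroxyl and the acetyl carbonyl in a syn five-membered chelate, the silyloxy-bearing ring carbon (better able to carry positive charge than the enyne vinyl carbon) shifts suprafacially with retention from the carbinol carbon to the carbonyl carbon, the ring grows from five to six members with the conjugated enone as thermodynamic sink, and the chelate geometry places the new tertiary hydroxyl cis to the silyloxy group (6R); the closest known reaction is the Lewis-acid α-ketol (acyloin) ring expansion of 1-acylcycloalkanols (D-homoannulation of 17-hydroxy-20-oxo steroids), which has not been shown for 1-acylcyclopent-2-en-1-ols that carry an alkyne and a competing vinyl migrating group.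

Step 13
Reactants: 19 (5R,6R)-5-[(TBS)oxy]-2-{[(TBDPS)oxy]methyl}-6-hydroxy-6-methyl-3-[(TMS)ethynyl]cyclohex-2-en-1-one
Product: 20 (5R,6R)-2-{[(TBDPS)oxy]methyl}-5,6-dihydroxy-6-methyl-3-[(TMS)ethynyl]cyclohex-2-en-1-one
Conditions: 48% aq. HF, MeCN, 0 °C
Reagents that add atoms: none
Why: Acidic fluoride desilylation cleaves the secondary TBS ether while the primary TBDPS ether and the alkynyl TMS group survive, and acid avoids retro-aldol of the β-hydroxy ketone.

Step 14
Reactants: 20 (5R,6R)-2-{[(TBDPS)oxy]methyl}-5,6-dihydroxy-6-methyl-3-[(TMS)ethynyl]cyclohex-2-en-1-one; 11 2-methoxy-3,4-bis(methoxymethoxy)-6-methylbenzoic acid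
Product: 22 (1R,6R)-4-{[(TBDPS)oxy]methyl}-6-hydroxy-6-methyl-5-oxo-3-[(TMS)ethynyl]cyclohex-3-en-1-yl 2-methoxy-3,4-bis(methoxymethoxy)-6-methylbenzoate, via acid chloride 21 (not isolated)
Conditions: 11, 1-chloro-N,N,2-trimethylprop-1-en-1-amine, CH2Cl2, 0 °C → rt; then 20, DMAP, pyridine, CH2Cl2, 35 °C
Reagents that add atoms: none
Why: DMAP-catalysed acylation by the acid chloride (made under neutral conditions that spare the MOM ethers) takes the secondary hydroxyl selectively over the tertiary one, with retention at the carbinol carbon.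

Step 15
Reactants: 22 (1R,6R)-4-{[(TBDPS)oxy]methyl}-6-hydroxy-6-methyl-5-oxo-3-[(TMS)ethynyl]cyclohex-3-en-1-yl 2-methoxy-3,4-bis(methoxymethoxy)-6-methylbenzoate
Product: 23 (1R,6R)-3-ethynyl-6-hydroxy-4-(hydroxymethyl)-6-methyl-5-oxocyclohex-3-en-1-yl 2-methoxy-3,4-bis(methoxymethoxy)-6-methylbenzoate
Conditions: Bu4NF, AcOH, THF, 0 °C → rt
Reagents that add atoms: none
Why: Fluoride desilylation removes the O-TBDPS and C-TMS groups together, and the acetic acid buffer suppresses base-induced loss of the β-aroyloxy group and early oxa-Michael closure.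

Step 16
Reactants: 23 (1R,6R)-3-ethynyl-6-hydroxy-4-(hydroxymethyl)-6-methyl-5-oxocyclohex-3-en-1-yl 2-methoxy-3,4-bis(methoxymethoxy)-6-methylbenzoate; 24 (2E)-3-iodoprop-2-enoic acid
Product: 25 (2E)-5-[(4R,5R)-4-hydroxy-2-(hydroxymethyl)-5-{[2-methoxy-3,4-bis(methoxymethoxy)-6-methylbenzoyl]oxy}-4-methyl-3-oxocyclohex-1-en-1-yl]pent-2-en-4-ynoic acid
Conditions: PdCl2(PPh3)2 (5 mol %), CuI (10 mol %), Et3N, THF, rt, degassed
Reagents that add atoms: none
Why: Sonogashira coupling of the terminal alkyne with the vinyl iodide proceeds with retention of the E geometry and tolerates the free acid as its ammonium salt.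

Step 17
Reactants: 25 (2E)-5-[(4R,5R)-4-hydroxy-2-(hydroxymethyl)-5-{[2-methoxy-3,4-bis(methoxymethoxy)-6-methylbenzoyl]oxy}-4-methyl-3-oxocyclohex-1-en-1-yl]pent-2-en-4-ynoic acid
Product: 26 (2E)-3-[(6R,7R)-7-hydroxy-6-{[2-methoxy-3,4-bis(methoxymethoxy)-6-methylbenzoyl]oxy}-7-methyl-8-oxo-5,6,7,8-tetrahydro-1H-isochromen-3-yl]prop-2-enoic acid
Conditions: AgOTf (10 mol %), CH2Cl2, rt, dark
Reagents that add atoms: none
Why: π-Acid-catalysed 6-endo-dig hydroalkoxylation (cycloisomerisation) closes the pyran, because the ring ketone polarises the alkyne so that the hydroxyl attacks the distal carbon and the product is a stabilised vinylogous ester.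

Step 18
Reactants: 26 (2E)-3-[(6R,7R)-7-hydroxy-6-{[2-methoxy-3,4-bis(methoxymethoxy)-6-methylbenzoyl]oxy}-7-methyl-8-oxo-5,6,7,8-tetrahydro-1H-isochromen-3-yl]prop-2-enoic acid
Product: 27 (2E)-3-[(6R,7R)-6-[(3,4-dihydroxy-2-methoxy-6-methylbenzoyl)oxy]-7-hydroxy-7-methyl-8-oxo-5,6,7,8-tetrahydro-1H-isochromen-3-yl]prop-2-enoic acid (CNP0446308.2)
Conditions: CF3CO2H/CH2Cl2 (1:4), 0 °C; aqueous work-up
Reagents that add atoms: none
Why: Acidolysis of the two aryl MOM acetals frees the catechol without base, so the β-aroyloxy enone, the hindered ester and both stereocentres are untouched.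

**Compound list**

1 | 4-methylphenol (p-cresol) | Cc1ccc(O)cc1 | starting material
2 | 4-methylcyclohexa-3,5-diene-1,2-dione (4-methyl-1,2-benzoquinone) | CC1=CC(=O)C(=O)C=C1 | intermediate
3 | 4-methylbenzene-1,2-diol | Cc1ccc(O)c(O)c1 | intermediate
4 | 1,2-bis(methoxymethoxy)-4-methylbenzene | COCOc1ccc(C)cc1OCOC | intermediate
5 | 1-bromo-4,5-bis(methoxymethoxy)-2-methylbenzene | COCOc1cc(C)c(Br)cc1OCOC | intermediate
6 | [2-bromo-5,6-bis(methoxymethoxy)-3-methylphenyl]lithium | COCOc1cc(C)c(Br)c([Li])c1OCOC | intermediate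
7 | diisopropyl [2-bromo-5,6-bis(methoxymethoxy)-3-methylphenyl]boronate | COCOc1cc(C)c(Br)c(B(OC(C)C)OC(C)C)c1OCOC | intermediate
8 | 2-bromo-5,6-bis(methoxymethoxy)-3-methylphenol | COCOc1cc(C)c(Br)c(O)c1OCOC | intermediate
9 | 1-bromo-2-methoxy-3,4-bis(methoxymethoxy)-6-methylbenzene | COCOc1cc(C)c(Br)c(OC)c1OCOC | intermediate
10 | [2-methoxy-3,4-bis(methoxymethoxy)-6-methylphenyl]lithium | COCOc1cc(C)c([Li])c(OC)c1OCOC | intermediate
11 | 2-methoxy-3,4-bis(methoxymethoxy)-6-methylbenzoic acid | COCOc1cc(C)c(C(=O)O)c(OC)c1OCOC | intermediate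
12 | (4R)-4-[(tert-butyldimethylsilyl)oxy]cyclopent-2-en-1-one | O=C1C=C[C@H](O[Si](C)(C)C(C)(C)C)C1 | starting material
13 | (4R)-4-[(tert-butyldimethylsilyl)oxy]-2-(hydroxymethyl)cyclopent-2-en-1-one | O=C1C(CO)=C[C@H](O[Si](C)(C)C(C)(C)C)C1 | intermediate
14 | (4R)-4-[(tert-butyldimethylsilyl)oxy]-2-{[(tert-butyldiphenylsilyl)oxy]methyl}cyclopent-2-en-1-one | O=C1C(CO[Si](c2ccccc2)(c2ccccc2)C(C)(C)C)=C[C@H](O[Si](C)(C)C(C)(C)C)C1 | intermediate
15 | (1S,4R)-4-[(tert-butyldimethylsilyl)oxy]-2-{[(tert-butyldiphenylsilyl)oxy]methyl}-1-[(trimethylsilyl)ethynyl]cyclopent-2-en-1-ol | O[C@]1(C#C[Si](C)(C)C)C(CO[Si](c2ccccc2)(c2ccccc2)C(C)(C)C)=C[C@H](O[Si](C)(C)C(C)(C)C)C1 | intermediate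
16 | (5R)-5-[(tert-butyldimethylsilyl)oxy]-2-{[(tert-butyldiphenylsilyl)oxy]methyl}-3-[(trimethylsilyl)ethynyl]cyclopent-2-en-1-one | O=C1[C@H](O[Si](C)(C)C(C)(C)C)CC(C#C[Si](C)(C)C)=C1CO[Si](c1ccccc1)(c1ccccc1)C(C)(C)C | intermediate
17 | (1S,5R)-5-[(tert-butyldimethylsilyl)oxy]-2-{[(tert-butyldiphenylsilyl)oxy]methyl}-1-(1-ethoxyethenyl)-3-[(trimethylsilyl)ethynyl]cyclopent-2-en-1-ol | C=C(OCC)[C@]1(O)C(CO[Si](c2ccccc2)(c2ccccc2)C(C)(C)C)=C(C#C[Si](C)(C)C)C[C@H]1O[Si](C)(C)C(C)(C)C | intermediate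
18 | 1-[(1S,5R)-5-[(tert-butyldimethylsilyl)oxy]-2-{[(tert-butyldiphenylsilyl)oxy]methyl}-1-hydroxy-3-[(trimethylsilyl)ethynyl]cyclopent-2-en-1-yl]ethan-1-one | CC(=O)[C@]1(O)C(CO[Si](c2ccccc2)(c2ccccc2)C(C)(C)C)=C(C#C[Si](C)(C)C)C[C@H]1O[Si](C)(C)C(C)(C)C | intermediate
19 | (5R,6R)-5-[(tert-butyldimethylsilyl)oxy]-2-{[(tert-butyldiphenylsilyl)oxy]methyl}-6-hydroxy-6-methyl-3-[(trimethylsilyl)ethynyl]cyclohex-2-en-1-one | CC(C)(C)[Si](C)(C)O[C@@H]1CC(C#C[Si](C)(C)C)=C(CO[Si](c2ccccc2)(c2ccccc2)C(C)(C)C)C(=O)[C@]1(C)O | intermediate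
20 | (5R,6R)-2-{[(tert-butyldiphenylsilyl)oxy]methyl}-5,6-dihydroxy-6-methyl-3-[(trimethylsilyl)ethynyl]cyclohex-2-en-1-one | O[C@@H]1CC(C#C[Si](C)(C)C)=C(CO[Si](c2ccccc2)(c2ccccc2)C(C)(C)C)C(=O)[C@]1(C)O | intermediate
21 | 2-methoxy-3,4-bis(methoxymethoxy)-6-methylbenzoyl chloride | COCOc1cc(C)c(C(=O)Cl)c(OC)c1OCOC | intermediate
22 | (1R,6R)-4-{[(tert-butyldiphenylsilyl)oxy]methyl}-6-hydroxy-6-methyl-5-oxo-3-[(trimethylsilyl)ethynyl]cyclohex-3-en-1-yl 2-methoxy-3,4-bis(methoxymethoxy)-6-methylbenzoate | COc1c(OCOC)c(OCOC)cc(C)c1C(=O)O[C@@H]1CC(C#C[Si](C)(C)C)=C(CO[Si](c2ccccc2)(c2ccccc2)C(C)(C)C)C(=O)[C@]1(C)O | intermediate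
23 | (1R,6R)-3-ethynyl-6-hydroxy-4-(hydroxymethyl)-6-methyl-5-oxocyclohex-3-en-1-yl 2-methoxy-3,4-bis(methoxymethoxy)-6-methylbenzoate | COc1c(OCOC)c(OCOC)cc(C)c1C(=O)O[C@@H]1CC(C#C)=C(CO)C(=O)[C@]1(C)O | intermediate
24 | (2E)-3-iodoprop-2-enoic acid | OC(=O)/C=C/I | starting material
25 | (2E)-5-[(4R,5R)-4-hydroxy-2-(hydroxymethyl)-5-{[2-methoxy-3,4-bis(methoxymethoxy)-6-methylbenzoyl]oxy}-4-methyl-3-oxocyclohex-1-en-1-yl]pent-2-en-4-ynoic acid | COc1c(OCOC)c(OCOC)cc(C)c1C(=O)O[C@@H]1CC(C#C/C=C/C(=O)O)=C(CO)C(=O)[C@]1(C)O | intermediate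
26 | (2E)-3-[(6R,7R)-7-hydroxy-6-{[2-methoxy-3,4-bis(methoxymethoxy)-6-methylbenzoyl]oxy}-7-methyl-8-oxo-5,6,7,8-tetrahydro-1H-isochromen-3-yl]prop-2-enoic acid | COc1c(OCOC)c(OCOC)cc(C)c1C(=O)O[C@@H]1CC2=C(COC(/C=C/C(=O)O)=C2)C(=O)[C@]1(C)O | intermediate
27 | (2E)-3-[(6R,7R)-6-[(3,4-dihydroxy-2-methoxy-6-methylbenzoyl)oxy]-7-hydroxy-7-methyl-8-oxo-5,6,7,8-tetrahydro-1H-isochromen-3-yl]prop-2-enoic acid | COc1c(O)c(O)cc(C)c1C(=O)O[C@@H]1CC2=C(COC(/C=C/C(=O)O)=C2)C(=O)[C@]1(C)O | target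

**Step count and risks**

Total step count: 18. Longest linear sequence: 12 steps (steps 7 to 18, from compound 12); the arene branch is 6 steps and joins at step 14.

The three steps most likely to fail:

Step 12 (the proposed new ring expansion). The ring vinyl carbon may shift instead of the silyloxy-bearing carbon; that gives the unconjugated isomer. Fallback with known chemistry: it sets out from ketol 18. 48% aq. HF in MeCN removes the secondary silyl ether and gives 1-[(1S,5R)-2-{[(tert-butyldiphenylsilyl)oxy]methyl}-1,5-dihydroxy-3-[(trimethylsilyl)ethynyl]cyclopent-2-en-1-yl]ethan-1-one F1. F1 is then treated with NiCl2·6H2O and N,N,N′,N′-tetramethylethylenediamine in MeOH at 60 °C. This is the divalent-nickel/diamine 1,2-carbon shift known from C-2 epimerisation of aldoses and from branched-chain sugars: the carbonyl oxygen and both hydroxyls bind the metal on one face, only the hydroxyl-bearing carbon can migrate, and the shift is stereospecific, so the cis-diol results. It comes back to the route at diol 20, and step 13 is then not needed. The free β-hydroxy ketol can also undergo retro-aldol, which would erode optical purity, so the temperature should be kept as low as the shift allows.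

Step 14 (esterification). A di-ortho-substituted aroyl chloride must acylate a secondary alcohol next to a quaternary carbinol in a β-hydroxy ketone that is prone to retro-aldol. Fallback: install the ester before the ring expansion, on the less hindered cyclopentenone. It sets out from enone 16. Aqueous HF in MeCN gives (5R)-2-{[(tert-butyldiphenylsilyl)oxy]methyl}-5-hydroxy-3-[(trimethylsilyl)ethynyl]cyclopent-2-en-1-one F2. Acylation with acid chloride 21 (DMAP, pyridine) gives the aroyloxy enone F3. 1-Ethoxyvinyllithium adds anti to the ester and gives the enol ether carbinol F4, which dilute HCl hydrolyses to the aroyloxy ketol F5. The Sc(OTf)3 shift of F5 then leads to ester 22, where the route is rejoined; in this order the migrating carbon is less electron-rich, which is why it is the fallback and not the main line.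

Step 17 (6-endo against 5-exo closure). The acrylic acid polarises the alkyne in the opposite sense to the ring ketone, so some 5-exo alkylidene dihydrofuran may form. Fallback: electrophile-driven closure and dehalogenation. It sets out from enyne acid 25. I2 and NaHCO3 in MeCN at 0 °C give the 4-iodo-1H-isochromenone F6, because the iodonium ion opens at the alkenyl-substituted carbon (Larock-type 6-endo iodocyclisation). Pd(OAc)2/PPh3 with HCO2H and Et3N in DMF then replaces iodine by hydrogen and gives 26, where the route is rejoined.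

**Further compounds**

F1 | step 12 | 1-[(1S,5R)-2-{[(tert-butyldiphenylsilyl)oxy]methyl}-1,5-dihydroxy-3-[(trimethylsilyl)ethynyl]cyclopent-2-en-1-yl]ethan-1-one | CC(=O)[C@]1(O)C(CO[Si](c2ccccc2)(c2ccccc2)C(C)(C)C)=C(C#C[Si](C)(C)C)C[C@H]1O
F2 | step 14 | (5R)-2-{[(tert-butyldiphenylsilyl)oxy]methyl}-5-hydroxy-3-[(trimethylsilyl)ethynyl]cyclopent-2-en-1-one | O=C1[C@H](O)CC(C#C[Si](C)(C)C)=C1CO[Si](c1ccccc1)(c1ccccc1)C(C)(C)C
F3 | step 14 | (1R)-3-{[(tert-butyldiphenylsilyl)oxy]methyl}-2-oxo-4-[(trimethylsilyl)ethynyl]cyclopent-3-en-1-yl 2-methoxy-3,4-bis(methoxymethoxy)-6-methylbenzoate | O=C1[C@H](OC(=O)c2c(C)cc(OCOC)c(OCOC)c2OC)CC(C#C[Si](C)(C)C)=C1CO[Si](c1ccccc1)(c1ccccc1)C(C)(C)C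
F4 | step 14 | (1R,2S)-3-{[(tert-butyldiphenylsilyl)oxy]methyl}-2-(1-ethoxyethenyl)-2-hydroxy-4-[(trimethylsilyl)ethynyl]cyclopent-3-en-1-yl 2-methoxy-3,4-bis(methoxymethoxy)-6-methylbenzoate | C=C(OCC)[C@]1(O)C(CO[Si](c2ccccc2)(c2ccccc2)C(C)(C)C)=C(C#C[Si](C)(C)C)C[C@H]1OC(=O)c1c(C)cc(OCOC)c(OCOC)c1OC
F5 | step 14 | (1R,2S)-2-acetyl-3-{[(tert-butyldiphenylsilyl)oxy]methyl}-2-hydroxy-4-[(trimethylsilyl)ethynyl]cyclopent-3-en-1-yl 2-methoxy-3,4-bis(methoxymethoxy)-6-methylbenzoate | CC(=O)[C@]1(O)C(CO[Si](c2ccccc2)(c2ccccc2)C(C)(C)C)=C(C#C[Si](C)(C)C)C[C@H]1OC(=O)c1c(C)cc(OCOC)c(OCOC)c1OC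
F6 | step 17 | (2E)-3-[(6R,7R)-7-hydroxy-4-iodo-6-{[2-methoxy-3,4-bis(methoxymethoxy)-6-methylbenzoyl]oxy}-7-methyl-8-oxo-5,6,7,8-tetrahydro-1H-isochromen-3-yl]prop-2-enoic acid | COc1c(OCOC)c(OCOC)cc(C)c1C(=O)O[C@@H]1CC2=C(COC(/C=C/C(=O)O)=C2I)C(=O)[C@]1(C)O
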